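**Retrosynthetic overview**

- Rings A and D are the two 3-hydroxyphenyl rings, ring B is the para-disubstituted ring, ring C the 1,2,4-trisubstituted ring. The plan rests on ring C: its C–OH and C–O–aryl carbons are adjacent and the CH2CH2–ring D chain is para to the C–OH, which is the pattern of a 6-aryloxy-4-alkylcyclohex-2-enone one oxidation level below the arene.
- Target 21 ⇐ cleavage of two methyl ethers of 19 ⇐ dehydrogenation of cyclohexenone 17.
- 17 ⇐ Michael–aldol annulation of aryloxyacetone 9 with 2-methylidene aldehyde 14 (OCH2 carbon of 9 to the =CH2 carbon of 14; CH3 carbon of 9 to the CHO carbon of 14).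
- 9 ⇐ bibenzyl phenol 7 + chloroacetone (the ether oxygen is set by SN2, not by aryl–oxygen coupling); 7 ⇐ Wittig reaction and hydrogenation; 14 ⇐ Heck reaction of 3-iodoanisole with but-3-en-1-ol, then α-methylenation.
- Ring order: rings A, B and D are bought as arenes; ring C is the only ring made, closed in step 7 and aromatised in step 8.

Key step: step 7

Assumption: enal 14 is used freshly prepared because 2-alkylacroleins dimerise on storage, and enone 17 is carried on as its racemic cis/trans mixture because both stereocentres vanish in step 8 and the target has none.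

**Route**

Step 1
Reactants: 1 3-methoxybenzyl bromide
Product: 2 (3-methoxybenzyl)triphenylphosphonium bromide
Conditions: PPh3, toluene, reflux
Reagents that add atoms: triphenylphosphine, c1ccc(cc1)P(c1ccccc1)c1ccccc1
Why: SN2 quaternisation of triphenylphosphine by the benzylic bromide (phosphonium salt formation), with the salt expected to crystallise from toluene.

Step 2
Reactants: 2 (3-methoxybenzyl)triphenylphosphonium bromide; 3 4-(benzyloxy)benzaldehyde
Product: 5 1-(benzyloxy)-4-[2-(3-methoxyphenyl)ethenyl]benzene (E/Z mixture), via phosphorus ylide 4 (not isolated)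
Conditions: KOtBu, THF, 0 °C; then 3, 0 °C → rt
Reagents that add atoms: none
Why: Wittig olefination, in which the semi-stabilised benzylic ylide 4 condenses with the non-enolisable aldehyde 3 to the stilbene as an E/Z mixture whose geometry is irrelevant because the double bond is hydrogenated in step 3.

Step 3
Reactants: 5 1-(benzyloxy)-4-[2-(3-methoxyphenyl)ethenyl]benzene
Product: 7 4-[2-(3-methoxyphenyl)ethyl]phenol, via saturated benzyl ether 6 (not isolated)
Conditions: H2 (1 atm), Pd/C (palladium on carbon, 10 wt%), EtOH/EtOAc, rt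
Reagents that add atoms: none
Why: Heterogeneous catalytic hydrogenation saturates the stilbene double bond and then cleaves the benzyl aryl ether by hydrogenolysis while the aryl methyl ether is inert, so one operation should deliver the free bibenzyl phenol.

Step 4
Reactants: 7 4-[2-(3-methoxyphenyl)ethyl]phenol; 8 chloroacetone
Product: 9 1-{4-[2-(3-methoxyphenyl)ethyl]phenoxy}propan-2-one
Conditions: K2CO3, acetone, reflux
Reagents that add atoms: none
Why: Williamson ether synthesis, in which the phenoxide displaces chloride from the highly SN2-reactive α-chloro ketone and so installs the oxygen of the future diaryl ether without any aryl–oxygen coupling.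

Step 5
Reactants: 10 3-iodoanisole; 11 but-3-en-1-ol
Product: 12 4-(3-methoxyphenyl)butanal
Conditions: Pd(OAc)2 (3 mol%), LiOAc, LiCl, Bu4NCl, DMF, 65 °C
Reagents that add atoms: none
Why: Heck reaction of an aryl iodide with a homoallylic alcohol under phosphine-free Jeffery conditions, in which the aryl group adds to the terminal alkene carbon, palladium walks along the chain by β-hydride elimination and re-insertion to the carbinol carbon, and the released enol tautomerises to the saturated aldehyde.

Step 6
Reactants: 12 4-(3-methoxyphenyl)butanal; 13 formaldehyde (37% aqueous)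
Product: 14 4-(3-methoxyphenyl)-2-methylidenebutanal
Conditions: pyrrolidine (10 mol%), EtCO2H (10 mol%), iPrOH, 45 °C
Reagents that add atoms: none
Why: Amine-catalysed α-methylenation (Mannich condensation and elimination), in which the pyrrolidine enamine of 12 attacks the formaldehyde-derived iminium ion and β-elimination of the amine leaves the 2-methylidene aldehyde.

Step 7
Reactants: 9 1-{4-[2-(3-methoxyphenyl)ethyl]phenoxy}propan-2-one; 14 4-(3-methoxyphenyl)-2-methylidenebutanal
Product: 17 4-[2-(3-methoxyphenyl)ethyl]-6-{4-[2-(3-methoxyphenyl)ethyl]phenoxy}cyclohex-2-en-1-one (racemic cis/trans mixture), via keto aldehyde Michael adduct 15 (not isolated), via ketol 16 (not isolated)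
Conditions: 9 (1.5 equiv), pyrrolidine (0.3 equiv), AcOH (0.3 equiv), toluene, rt, 14 added over 8 h by syringe pump; then 80 °C; dilute aq. HCl work-up
Reagents that add atoms: none
Why: Pyrrolidinium acetate converts the electron-poor ketone 9 into its enamine mainly toward the oxygen-bearing carbon (as hydroxy- and alkoxyacetones do), and this carbon adds to the unsubstituted CH2 terminus of enal 14 (Stork enamine Michael addition) to give keto aldehyde 15 after hydrolysis. On warming, the methyl-side enamine or enol of 15, the only one that can reach the aldehyde through a six-membered transition state, closes the future ring C by a 6-(enolendo)-exo-trig aldol addition to ketol 16, and loss of water into conjugation gives enone 17. The closest known reaction type is the Robinson annulation in its enamine form (α,α'-annulation of ketone enamines with acroleins). The two new stereocentres (C4 and C6 of 17) are not controlled and need not be, since both become sp2 carbons in step 8. Regiochemistry needs no control either, because bond formation in the opposite order (methyl carbon to CH2, oxygen-bearing carbon to CHO) would give the 2-aryloxy-4-alkylcyclohex-2-enone, which leads to the same phenol 19. The selectivity that matters is cross-annulation over self-condensation of the enal and double Michael addition, and slow addition of 14 to an excess of 9 should secure it.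

Step 8
Reactants: 17 4-[2-(3-methoxyphenyl)ethyl]-6-{4-[2-(3-methoxyphenyl)ethyl]phenoxy}cyclohex-2-en-1-one
Product: 19 4-[2-(3-methoxyphenyl)ethyl]-2-{4-[2-(3-methoxyphenyl)ethyl]phenoxy}phenol, via cross-conjugated dienone 18 (not isolated)
Conditions: Pd(OCOCF3)2 (5 mol%), 2-(dimethylamino)pyridine (10 mol%), TsOH (20 mol%), O2 (1 atm), DMSO, 80 °C
Reagents that add atoms: none
Why: Aerobic palladium-catalysed dehydrogenation of a cyclohexenone to a phenol, in which a divalent palladium enolate at C6 undergoes β-hydride elimination from C5 to dienone 18, which tautomerises to the arene while O2 reoxidises the zerovalent palladium; the two stereocentres of 17 are erased here.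

Step 9
Reactants: 19 4-[2-(3-methoxyphenyl)ethyl]-2-{4-[2-(3-methoxyphenyl)ethyl]phenoxy}phenol
Product: 21 perrottetin E, via tris(dibromoboryloxy) intermediate 20 (not isolated)
Conditions: BBr3 (6 equiv), CH2Cl2, −78 °C → rt; then H2O, 0 °C
Reagents that add atoms: none
Why: Lewis-acid cleavage of aryl methyl ethers, in which BBr3 coordinates each methoxy oxygen and bromide removes the methyl group by SN2 while the diaryl ether and bibenzyl chains are inert, and hydrolysis of the aryloxyboron bromides 20 on work-up releases the three phenols.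

**Compound list**

1 | 3-methoxybenzyl bromide | COc1cccc(CBr)c1 | starting material
2 | (3-methoxybenzyl)triphenylphosphonium bromide | COc1cccc(C[P+](c2ccccc2)(c2ccccc2)c2ccccc2)c1.[Br-] | intermediate
3 | 4-(benzyloxy)benzaldehyde | O=Cc1ccc(OCc2ccccc2)cc1 | starting material
4 | (3-methoxybenzylidene)triphenylphosphorane | COc1cccc(C=P(c2ccccc2)(c2ccccc2)c2ccccc2)c1 | intermediate
5 | 1-(benzyloxy)-4-[2-(3-methoxyphenyl)ethenyl]benzene (E/Z mixture) | COc1cccc(C=Cc2ccc(OCc3ccccc3)cc2)c1 | intermediate
6 | 1-(benzyloxy)-4-[2-(3-methoxyphenyl)ethyl]benzene | COc1cccc(CCc2ccc(OCc3ccccc3)cc2)c1 | intermediate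
7 | 4-[2-(3-methoxyphenyl)ethyl]phenol | COc1cccc(CCc2ccc(O)cc2)c1 | intermediate
8 | chloroacetone (1-chloropropan-2-one) | CC(=O)CCl | starting material
9 | 1-{4-[2-(3-methoxyphenyl)ethyl]phenoxy}propan-2-one | CC(=O)COc1ccc(CCc2cccc(OC)c2)cc1 | intermediate
10 | 3-iodoanisole (1-iodo-3-methoxybenzene) | COc1cccc(I)c1 | starting material
11 | but-3-en-1-ol | C=CCCO | starting material
12 | 4-(3-methoxyphenyl)butanal | COc1cccc(CCCC=O)c1 | intermediate
13 | formaldehyde | C=O | starting material
14 | 4-(3-methoxyphenyl)-2-methylidenebutanal | C=C(CCc1cccc(OC)c1)C=O | intermediate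
15 | 2-[2-(3-methoxyphenyl)ethyl]-4-{4-[2-(3-methoxyphenyl)ethyl]phenoxy}-5-oxohexanal (mixture of diastereomers, racemic) | CC(=O)C(Oc1ccc(CCc2cccc(OC)c2)cc1)CC(CCc1cccc(OC)c1)C=O | intermediate
16 | 3-hydroxy-4-[2-(3-methoxyphenyl)ethyl]-6-{4-[2-(3-methoxyphenyl)ethyl]phenoxy}cyclohexan-1-one (mixture of diastereomers, racemic) | COc1cccc(CCC2CC(Oc3ccc(CCc4cccc(OC)c4)cc3)C(=O)CC2O)c1 | intermediate
17 | 4-[2-(3-methoxyphenyl)ethyl]-6-{4-[2-(3-methoxyphenyl)ethyl]phenoxy}cyclohex-2-en-1-one (cis/trans mixture, racemic) | COc1cccc(CCC2C=CC(=O)C(Oc3ccc(CCc4cccc(OC)c4)cc3)C2)c1 | intermediate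
18 | 4-[2-(3-methoxyphenyl)ethyl]-2-{4-[2-(3-methoxyphenyl)ethyl]phenoxy}cyclohexa-2,5-dien-1-one (racemic) | COc1cccc(CCC2C=CC(=O)C(Oc3ccc(CCc4cccc(OC)c4)cc3)=C2)c1 | intermediate
19 | 4-[2-(3-methoxyphenyl)ethyl]-2-{4-[2-(3-methoxyphenyl)ethyl]phenoxy}phenol | COc1cccc(CCc2ccc(Oc3cc(CCc4cccc(OC)c4)ccc3O)cc2)c1 | intermediate
20 | tris(dibromoboryl) derivative of perrottetin E (each of the three phenolic oxygens bearing BBr2) | BrB(Br)Oc1cccc(CCc2ccc(Oc3cc(CCc4cccc(OB(Br)Br)c4)ccc3OB(Br)Br)cc2)c1 | intermediate
21 | perrottetin E, 3-[2-(4-{2-hydroxy-5-[2-(3-hydroxyphenyl)ethyl]phenoxy}phenyl)ethyl]phenol | Oc1cccc(CCc2ccc(Oc3cc(CCc4cccc(O)c4)ccc3O)cc2)c1 | target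

**Step count**

Total steps: 9. Longest linear sequence: 7 steps (steps 1, 2, 3, 4, 7, 8, 9); the enal branch (steps 5, 6) joins at step 7.

**Steps most likely to fail**

Step 7. Oligomerisation or self-condensation of enal 14, or a second Michael addition to the adduct, may outrun the cross-annulation, and the ring closure may stall at the open keto aldehyde. The fallback activates the ketone as a β-keto ester and sets out from phenol 7 and enal 14. Alkylation of 7 with ethyl 4-chloroacetoacetate (NaH, 2.2 equiv, THF, 0 °C → rt) should give ethyl 4-{4-[2-(3-methoxyphenyl)ethyl]phenoxy}-3-oxobutanoate F1. Its doubly activated C2 should add to 14 under catalytic NaOEt in EtOH to give ethyl 2-({4-[2-(3-methoxyphenyl)ethyl]phenoxy}acetyl)-4-formyl-6-(3-methoxyphenyl)hexanoate F2. Piperidinium acetate in toluene at reflux should close F2 through the aryloxy-bearing carbon to ethyl 4-hydroxy-5-[2-(3-methoxyphenyl)ethyl]-3-{4-[2-(3-methoxyphenyl)ethyl]phenoxy}-2-oxocyclohexane-1-carboxylate F3, which dehydrates to ethyl 5-[2-(3-methoxyphenyl)ethyl]-3-{4-[2-(3-methoxyphenyl)ethyl]phenoxy}-2-oxocyclohex-3-ene-1-carboxylate F4. Dealkoxycarbonylation (LiCl cat., wet DMSO, 150 °C) should then give 4-[2-(3-methoxyphenyl)ethyl]-2-{4-[2-(3-methoxyphenyl)ethyl]phenoxy}cyclohex-2-en-1-one F5. Under the conditions of step 8, F5 is dehydrogenated through the same dienone 18, and the route is rejoined at phenol 19.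

Step 8. The catalytic dehydrogenation may stop short of full conversion, or the oxidising conditions may degrade the electron-rich product or cost the aryloxy group. The fallback introduces the second double bond by selenoxide elimination and sets out from 17. Kinetic deprotonation at the aryloxy-bearing C6 (LiN(iPr)2, THF, −78 °C) and trapping with PhSeCl should give 4-[2-(3-methoxyphenyl)ethyl]-6-{4-[2-(3-methoxyphenyl)ethyl]phenoxy}-6-(phenylselanyl)cyclohex-2-en-1-one F6. Oxidation (30% H2O2, pyridine, CH2Cl2, 0 °C → rt) should give the selenoxide 6-(benzeneseleninyl)-4-[2-(3-methoxyphenyl)ethyl]-6-{4-[2-(3-methoxyphenyl)ethyl]phenoxy}cyclohex-2-en-1-one F7. Its syn-elimination toward C5 gives dienone 18, which tautomerises, and the route is rejoined at 19.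

Step 5. Aryl insertion at the internal alkene carbon, or incomplete migration of palladium along the chain, may give a branched aldehyde and unsaturated alcohols that are hard to separate from 12. The fallback fixes the regiochemistry through an alkyne and sets out from 10. Sonogashira coupling with but-3-yn-1-ol (PdCl2(PPh3)2, CuI, Et3N, rt) should give 4-(3-methoxyphenyl)but-3-yn-1-ol F8. Hydrogenation (H2, Pd/C, EtOH, rt) should give 4-(3-methoxyphenyl)butan-1-ol F9. Oxidation (TEMPO cat., KBr cat., NaOCl, NaHCO3, CH2Cl2/H2O, 0 °C) then returns the route at aldehyde 12.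

**Further compounds**

F1 | step 7 | ethyl 4-{4-[2-(3-methoxyphenyl)ethyl]phenoxy}-3-oxobutanoate | CCOC(=O)CC(=O)COc1ccc(CCc2cccc(OC)c2)cc1
F2 | step 7 | ethyl 2-({4-[2-(3-methoxyphenyl)ethyl]phenoxy}acetyl)-4-formyl-6-(3-methoxyphenyl)hexanoate (mixture of diastereomers) | CCOC(=O)C(CC(CCc1cccc(OC)c1)C=O)C(=O)COc1ccc(CCc2cccc(OC)c2)cc1
F3 | step 7 | ethyl 4-hydroxy-5-[2-(3-methoxyphenyl)ethyl]-3-{4-[2-(3-methoxyphenyl)ethyl]phenoxy}-2-oxocyclohexane-1-carboxylate (mixture of diastereomers) | CCOC(=O)C1CC(CCc2cccc(OC)c2)C(O)C(Oc2ccc(CCc3cccc(OC)c3)cc2)C1=O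
F4 | step 7 | ethyl 5-[2-(3-methoxyphenyl)ethyl]-3-{4-[2-(3-methoxyphenyl)ethyl]phenoxy}-2-oxocyclohex-3-ene-1-carboxylate (mixture of diastereomers) | CCOC(=O)C1CC(CCc2cccc(OC)c2)C=C(Oc2ccc(CCc3cccc(OC)c3)cc2)C1=O
F5 | step 7 | 4-[2-(3-methoxyphenyl)ethyl]-2-{4-[2-(3-methoxyphenyl)ethyl]phenoxy}cyclohex-2-en-1-one (racemic) | O=C1CCC(CCc2cccc(OC)c2)C=C1Oc1ccc(CCc2cccc(OC)c2)cc1
F6 | step 8 | 4-[2-(3-methoxyphenyl)ethyl]-6-{4-[2-(3-methoxyphenyl)ethyl]phenoxy}-6-(phenylselanyl)cyclohex-2-en-1-one (mixture of diastereomers) | COc1cccc(CCC2C=CC(=O)C([Se]c3ccccc3)(Oc3ccc(CCc4cccc(OC)c4)cc3)C2)c1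
F7 | step 8 | 6-(benzeneseleninyl)-4-[2-(3-methoxyphenyl)ethyl]-6-{4-[2-(3-methoxyphenyl)ethyl]phenoxy}cyclohex-2-en-1-one (mixture of diastereomers) | COc1cccc(CCC2C=CC(=O)C([Se](=O)c3ccccc3)(Oc3ccc(CCc4cccc(OC)c4)cc3)C2)c1
F8 | step 5 | 4-(3-methoxyphenyl)but-3-yn-1-ol | COc1cccc(C#CCCO)c1
F9 | step 5 | 4-(3-methoxyphenyl)butan-1-ol | COc1cccc(CCCCO)c1
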